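**Retrosynthetic overview** (atom numbers follow germacrane numbering of the target)
1. Target ⇒ 8,9-diol 27 + side-chain acid 33; the C8 ester is made last.
2. 27 ⇒ seco enal/allylic bromide 23: the C6–C7 bond is made by intramolecular chromium allylation, which closes the ten-membered carbocycle and, by lactonisation, the γ-lactone (last two rings, one step).
3. 23 ⇒ furanone 16: C11–C13 come from methyl propiolate at a C7 aldehyde; the furanone (first ring) comes from α′-hydroxy ynone 15 by 5-endo cyclisation.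
4. 15 ⇒ key C1–C10 bond: an alkynoyl anion equivalent (lithiated benzotriazole N,O-acetal 13 carrying C1–C6) adds to methyl ketone 4 under chelation control, which sets C10.
5. 4 ⇒ L-proline aldol of hydroxyacetone (sets C8 and C9); 12 ⇒ Z-vinyl iodide from but-2-yn-1-ol + propargylic N,O-acetal 11.

Assumption: (S)-glyceraldehyde acetonide 2 (made from L-ascorbic acid) is treated as a purchasable starting material.

**Step 1**
Reactants: 1 hydroxyacetone; 2 (S)-glyceraldehyde acetonide
Product: 3 anti-keto-diol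
Conditions: L-proline (30 mol%), DMSO, excess 1, rt, 48 h
Reagents that add atoms: none
Why: L-proline-catalysed direct aldol (List type), in which the hydroxy enamine of 1 attacks the re face of the aldehyde through the hydrogen-bonded chair transition state to give the anti-diol that becomes C9/C8 of the target, matched with the Felkin preference of 2, whose own stereocentre is sacrificial and is cleaved off in step 9.

**Step 2**
Reactants: 3 anti-keto-diol
Product: 4 bis-acetonide methyl ketone
Conditions: 2-methoxypropene, PPTS (cat.), CH2Cl2, 0 °C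
Reagents that add atoms: 2-methoxypropene, COC(C)=C
Why: Kinetic ketalisation of the anti-1,2-diol gives the cis-dioxolane without moving the terminal acetonide and leaves the ring oxygen on C9 as a chelating group next to the ketone, with no stereocentre touched.

**Step 3**
Reactants: 5 but-2-yn-1-ol
Product: 7 (Z)-3-iodobut-2-en-1-ol, via cyclic vinylalanate 6 (not isolated)
Conditions: NaAlH2(OCH2CH2OMe)2, THF, 0 °C → rt; then I2, −78 → 0 °C
Reagents that add atoms: iodine, [I][I]
Why: Hydroxyl-directed trans-hydroalumination places aluminium on the distal alkyne carbon inside the five-membered alanate, and iodinolysis with retention gives the Z-vinyl iodide, which fixes the later C4=C5 geometry (C3 cis to C6).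

**Step 4**
Reactants: 7 (Z)-3-iodobut-2-en-1-ol
Product: 8 PMB ether of 7
Conditions: NaH, 4-methoxybenzyl chloride, Bu4NI (cat.), DMF, 0 °C
Reagents that add atoms: 4-methoxybenzyl chloride, COc1ccc(CCl)cc1
Why: Williamson etherification masks the allylic hydroxyl as a PMB ether that survives the organolithium step and can later be removed oxidatively under neutral conditions.

**Step 5**
Reactants: 9 3,3-diethoxyprop-1-yne; 10 1H-benzotriazole
Product: 11 1-(1-ethoxyprop-2-yn-1-yl)benzotriazole
Conditions: toluene, TsOH (cat.), 110 °C, EtOH distilled off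
Reagents that add atoms: none
Why: Acetal exchange with benzotriazole (Katritzky-type N,O-acetal formation) installs the 1-ethoxy-1-benzotriazolyl group that later stabilises a carbanion at C1 and is hydrolysed to a ketone.

**Step 6**
Reactants: 8 PMB ether; 11 propargylic N,O-acetal
Product: 12 Z-enyne N,O-acetal (C1–C6 fragment)
Conditions: Pd(PPh3)2Cl2 (3 mol%), CuI (5 mol%), Et3N, THF, rt
Reagents that add atoms: none
Why: Sonogashira coupling joins the terminal alkyne to the vinyl iodide with retention of the Z geometry and tolerates the N,O-acetal.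

**Step 7 (key step)**
Reactants: 12 Z-enyne N,O-acetal; 4 bis-acetonide methyl ketone
Product: 15 α′-hydroxy ynone, via lithiated N,O-acetal 13 (not isolated), via carbinol N,O-acetal 14 (not isolated)
Conditions: n-BuLi, THF, −78 °C; MgBr2·OEt2; 4, −78 → −40 °C; then 5% aq. oxalic acid, THF, 0 °C → rt
Reagents that add atoms: water, O
Why: Acyl anion addition in which the benzotriazole- and ethoxy-stabilised carbanion (an alkynoyl anion equivalent carrying C1–C6) attacks the ketone held in a five-membered magnesium chelate with the dioxolane oxygen on C9 from the face anti to C8 (Cram chelate control), setting the quaternary C10 with its oxygen syn to O9, after which mild acid unmasks the C1 ketone by loss of benzotriazole and ethanol.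

**Step 8**
Reactants: 15 α′-hydroxy ynone
Product: 16 3(2H)-furanone
Conditions: K2CO3 (0.2 equiv), MeOH, 0 °C → rt
Reagents that add atoms: none
Why: Base-mediated 5-endo-dig oxa-Michael addition of the tertiary hydroxyl to the ynone β-carbon (C3) closes the furanone without affecting C10, and avoiding a π-acid keeps the PMB ether oxygen from attacking the alkyne.

**Step 9**
Reactants: 16 3(2H)-furanone
Product: 17 C7 aldehyde
Conditions: H5IO6 (1.5 equiv), EtOAc, rt
Reagents that add atoms: none
Why: Periodic acid hydrolyses the less hindered terminal acetonide faster than the internal cis-dioxolane and cleaves the freed 1,2-diol in the same flask (Malaprade glycol cleavage), unveiling C7 as the aldehyde and removing the sacrificial stereocentre.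

**Step 10**
Reactants: 17 C7 aldehyde; 18 methyl propiolate
Product: 20 Baylis–Hillman-type adduct, via vinylalane 19 (not isolated)
Conditions: i-Bu2AlH, N-methylmorpholine N-oxide, THF, 0 °C; 18, 0 °C; then 17, 0 °C → rt; potassium sodium tartrate work-up
Reagents that add atoms: none
Why: Vinylalumination (hydroalumination of the propiolate, then carbonyl addition of the α-(methoxycarbonyl)vinyl alane) gives the Morita–Baylis–Hillman-type adduct without the amine base that could epimerise the cis-dioxolane aldehyde at C8; the new carbinol centre is uncontrolled and is erased in step 11.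

**Step 11**
Reactants: 20 Baylis–Hillman-type adduct
Product: 21 (Z)-2-(bromomethyl)enoate
Conditions: NBS, Me2S, CH2Cl2, 0 °C → rt
Reagents that add atoms: N-bromosuccinimide, O=C1CCC(=O)N1Br
Why: Corey–Kim-type activation of the allylic alcohol followed by SN2′ attack of bromide gives the thermodynamically preferred (Z)-2-(bromomethyl)enoate and removes the uncontrolled carbinol centre.

**Step 12**
Reactants: 21 (Z)-2-(bromomethyl)enoate
Product: 23 Z-enal allylic bromide, via allylic alcohol 22 (not isolated)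
Conditions: DDQ, CH2Cl2/pH 7 buffer, 0 °C; then MnO2, CH2Cl2, rt
Reagents that add atoms: none
Why: Oxidative PMB cleavage under buffered conditions followed at once by allylic oxidation with MnO2 gives the Z-enal before the free C6 hydroxyl can add to the furanone, and neither reagent touches the allylic bromide.

**Step 13**
Reactants: 23 Z-enal allylic bromide
Product: 26 macrolactone acetonide, via allylchromium dichloride 24 (not isolated), via ring-closed hydroxy ester 25 (not isolated)
Conditions: CrCl2 (10 equiv), THF, 0.002 M (syringe pump), rt → 40 °C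
Reagents that add atoms: none
Why: Intramolecular Nozaki–Hiyama-type (Barbier) allylation in which the allylchromium adds through C7 to the enal in a six-membered chair transition state to give the anti (6,7-trans) adduct, as in chromium-mediated closures of other germacranolide ten-membered rings; C6 is delivered to the face of C7 anti to C9 with the C8 hydrogen eclipsing the allyl unit (minimised allylic strain), and the trans-γ-alkoxide then lactonises onto the methyl ester, so C6 and C7 are set here.

**Step 14**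
Reactants: 26 macrolactone acetonide
Product: 27 8,9-diol
Conditions: TFA/H2O (9:1), CH2Cl2, 0 °C
Reagents that add atoms: none
Why: Acid hydrolysis of the isopropylidene ketal frees the 8,9-diol, while the lactone, furanone and exocyclic methylene tolerate brief aqueous acid and no stereocentre is touched.

**Step 15**
Reactants: 28 acetaldehyde; 29 tert-butyl acrylate
Product: 30 tert-butyl 3-hydroxy-2-methylidenebutanoate
Conditions: DABCO (0.2 equiv), neat, excess 28, rt, 5 d
Reagents that add atoms: none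
Why: Morita–Baylis–Hillman reaction of an unhindered aliphatic aldehyde with an acrylate; the racemic carbinol centre is removed in step 16.

**Step 16**
Reactants: 30 tert-butyl 3-hydroxy-2-methylidenebutanoate
Product: 32 tert-butyl (E)-2-(acetoxymethyl)but-2-enoate, via secondary acetate 31 (not isolated)
Conditions: Ac2O, pyridine, DMAP (cat.), CH2Cl2, 0 °C → rt; then DABCO (1 equiv), THF, 65 °C
Reagents that add atoms: acetic anhydride, CC(=O)OC(C)=O
Why: Acetylation followed by DABCO-mediated 1,3-transposition of the allylic acetate (SN2′ then SN2′ through the allylammonium salt) gives the thermodynamic primary acetate with the ester trans to the methyl group, which is the E geometry of the target side chain.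

**Step 17**
Reactants: 32 tert-butyl (E)-2-(acetoxymethyl)but-2-enoate
Product: 33 (E)-2-(acetoxymethyl)but-2-enoic acid
Conditions: TFA, CH2Cl2, 0 °C → rt
Reagents that add atoms: none
Why: Acidolysis of the tert-butyl ester (loss of 2-methylpropene) frees the acid without hydrolysing the acetate or isomerising the alkene.

**Step 18**
Reactants: 27 8,9-diol; 33 (E)-2-(acetoxymethyl)but-2-enoic acid
Product: 35 target, via mixed anhydride 34 (not isolated)
Conditions: 33 (1.05 equiv), 2,4,6-trichlorobenzoyl chloride, Et3N, toluene, rt; then 27, DMAP, 0 °C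
Reagents that add atoms: none
Why: Yamaguchi esterification, in which the mixed anhydride acylates the C8 hydroxyl in preference to the C9 hydroxyl because the latter is neopentylic (next to quaternary C10), and the thermodynamically favoured E-alkene of the acyl group is not isomerised.

**Compound list**
1 | hydroxyacetone (1-hydroxypropan-2-one) | CC(=O)CO | starting material
2 | (4S)-2,2-dimethyl-1,3-dioxolane-4-carbaldehyde ((S)-glyceraldehyde acetonide) | O=C[C@@H]1COC(C)(C)O1 | starting material
3 | (3S,4R)-4-[(4S)-2,2-dimethyl-1,3-dioxolan-4-yl]-3,4-dihydroxybutan-2-one (3,4-anti diol) | CC(=O)[C@@H](O)[C@@H](O)[C@@H]1COC(C)(C)O1 | intermediate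
4 | 1-[(4S,5S)-5-[(4S)-2,2-dimethyl-1,3-dioxolan-4-yl]-2,2-dimethyl-1,3-dioxolan-4-yl]ethan-1-one (cis-4,5-disubstituted dioxolane) | CC(=O)[C@H]1OC(C)(C)O[C@H]1[C@@H]2COC(C)(C)O2 | intermediate
5 | but-2-yn-1-ol | CC#CCO | starting material
6 | sodium 2,2-bis(2-methoxyethoxy)-3-methyl-2,5-dihydro-1,2-oxaluminol-2-uide (cyclic vinylalanate) | [Na+].CC1=CCO[Al-]1(OCCOC)OCCOC | intermediate (not isolated)
7 | (2Z)-3-iodobut-2-en-1-ol | OC/C=C(/C)I | intermediate
8 | 1-({[(2Z)-3-iodobut-2-en-1-yl]oxy}methyl)-4-methoxybenzene | COc1ccc(COC/C=C(/C)I)cc1 | intermediate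
9 | 3,3-diethoxyprop-1-yne | CCOC(OCC)C#C | starting material
10 | 1H-benzotriazole | c1ccc2[nH]nnc2c1 | starting material
11 | 1-(1-ethoxyprop-2-yn-1-yl)-1H-benzotriazole (racemic) | CCOC(C#C)n1nnc2ccccc21 | intermediate
12 | 1-{(4Z)-1-ethoxy-6-[(4-methoxyphenyl)methoxy]-4-methylhex-4-en-2-yn-1-yl}-1H-benzotriazole (racemic) | CCOC(C#C/C(C)=C\COCc1ccc(OC)cc1)n1nnc2ccccc21 | intermediate
13 | 1-lithio derivative of 12 (lithium on the carbon bearing ethoxy and benzotriazolyl) | CCOC([Li])(C#C/C(C)=C\COCc1ccc(OC)cc1)n1nnc2ccccc21 | intermediate (not isolated)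
14 | (2R,6Z)-3-(1H-benzotriazol-1-yl)-2-[(4S,5S)-5-[(4S)-2,2-dimethyl-1,3-dioxolan-4-yl]-2,2-dimethyl-1,3-dioxolan-4-yl]-3-ethoxy-8-[(4-methoxyphenyl)methoxy]-6-methyloct-6-en-4-yn-2-ol (both C3 epimers; formed as its metal alkoxide) | CCOC(C#C/C(C)=C\COCc1ccc(OC)cc1)(n1nnc2ccccc21)[C@](C)(O)[C@H]3OC(C)(C)O[C@H]3[C@@H]4COC(C)(C)O4 | intermediate (not isolated)
15 | (2R,6Z)-2-[(4S,5S)-5-[(4S)-2,2-dimethyl-1,3-dioxolan-4-yl]-2,2-dimethyl-1,3-dioxolan-4-yl]-2-hydroxy-8-[(4-methoxyphenyl)methoxy]-6-methyloct-6-en-4-yn-3-one | COc1ccc(COC/C=C(/C)C#CC(=O)[C@](C)(O)[C@H]2OC(C)(C)O[C@H]2[C@@H]3COC(C)(C)O3)cc1 | intermediate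
16 | (2R)-2-[(4S,5S)-5-[(4S)-2,2-dimethyl-1,3-dioxolan-4-yl]-2,2-dimethyl-1,3-dioxolan-4-yl]-5-{(2Z)-4-[(4-methoxyphenyl)methoxy]but-2-en-2-yl}-2-methylfuran-3(2H)-one | COc1ccc(COC/C=C(/C)C2=CC(=O)[C@](C)(O2)[C@H]3OC(C)(C)O[C@H]3[C@@H]4COC(C)(C)O4)cc1 | intermediate
17 | (4R,5S)-5-[(2R)-5-{(2Z)-4-[(4-methoxyphenyl)methoxy]but-2-en-2-yl}-2-methyl-3-oxo-2,3-dihydrofuran-2-yl]-2,2-dimethyl-1,3-dioxolane-4-carbaldehyde (cis-dioxolane) | COc1ccc(COC/C=C(/C)C2=CC(=O)[C@](C)(O2)[C@H]3OC(C)(C)O[C@H]3C=O)cc1 | intermediate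
18 | methyl prop-2-ynoate (methyl propiolate) | C#CC(=O)OC | starting material
19 | methyl 2-[bis(2-methylpropyl)alumanyl]prop-2-enoate | C=C(C(=O)OC)[Al](CC(C)C)CC(C)C | intermediate (not isolated)
20 | methyl 2-{hydroxy[(4S,5S)-5-[(2R)-5-{(2Z)-4-[(4-methoxyphenyl)methoxy]but-2-en-2-yl}-2-methyl-3-oxo-2,3-dihydrofuran-2-yl]-2,2-dimethyl-1,3-dioxolan-4-yl]methyl}prop-2-enoate (both carbinol epimers) | COc1ccc(COC/C=C(/C)C2=CC(=O)[C@](C)(O2)[C@H]3OC(C)(C)O[C@H]3C(O)C(=C)C(=O)OC)cc1 | intermediate
21 | methyl (2Z)-2-(bromomethyl)-3-[(4S,5S)-5-[(2R)-5-{(2Z)-4-[(4-methoxyphenyl)methoxy]but-2-en-2-yl}-2-methyl-3-oxo-2,3-dihydrofuran-2-yl]-2,2-dimethyl-1,3-dioxolan-4-yl]prop-2-enoate | COc1ccc(COC/C=C(/C)C2=CC(=O)[C@](C)(O2)[C@H]3OC(C)(C)O[C@H]3/C=C(\CBr)C(=O)OC)cc1 | intermediate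
22 | methyl (2Z)-2-(bromomethyl)-3-[(4S,5S)-5-{(2R)-5-[(2Z)-4-hydroxybut-2-en-2-yl]-2-methyl-3-oxo-2,3-dihydrofuran-2-yl}-2,2-dimethyl-1,3-dioxolan-4-yl]prop-2-enoate | OC/C=C(/C)C1=CC(=O)[C@](C)(O1)[C@H]2OC(C)(C)O[C@H]2/C=C(\CBr)C(=O)OC | intermediate (not isolated)
23 | methyl (2Z)-2-(bromomethyl)-3-[(4S,5S)-2,2-dimethyl-5-{(2R)-2-methyl-3-oxo-5-[(2Z)-4-oxobut-2-en-2-yl]-2,3-dihydrofuran-2-yl}-1,3-dioxolan-4-yl]prop-2-enoate | O=C/C=C(/C)C1=CC(=O)[C@](C)(O1)[C@H]2OC(C)(C)O[C@H]2/C=C(\CBr)C(=O)OC | intermediate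
24 | allylchromium dichloride derived from 23 (CrCl2 in place of Br) | O=C/C=C(/C)C1=CC(=O)[C@](C)(O1)[C@H]2OC(C)(C)O[C@H]2/C=C(\C[Cr](Cl)Cl)C(=O)OC | intermediate (not isolated)
25 | methyl (4Z,6R,7S,8S,9S,10R)-6-hydroxy-8,9-(isopropylidenedioxy)-1-oxo-3,10-epoxygermacra-2,4,11(13)-trien-12-oate (formed as its chromium alkoxide) | C=C(C(=O)OC)[C@H]1[C@H](O)/C=C(/C)C2=CC(=O)[C@](C)(O2)[C@@H](OC(C)(C)O3)[C@@H]31 | intermediate (not isolated)
26 | (4Z,6R,7S,8S,9S,10R)-8,9-(isopropylidenedioxy)-1-oxo-3,10-epoxygermacra-2,4,11(13)-trien-12,6-olide | C=C1C(=O)O[C@@H]2/C=C(/C)C3=CC(=O)[C@](C)(O3)[C@@H](OC(C)(C)O4)[C@@H]4[C@@H]12 | intermediate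
27 | (4Z,6R,7R,8S,9S,10R)-8,9-dihydroxy-1-oxo-3,10-epoxygermacra-2,4,11(13)-trien-12,6-olide (same spatial arrangement as 26; the C7 descriptor changes only formally) | C=C1C(=O)O[C@@H]2/C=C(/C)C3=CC(=O)[C@](C)(O3)[C@@H](O)[C@@H](O)[C@@H]12 | intermediate
28 | acetaldehyde | CC=O | starting material
29 | tert-butyl prop-2-enoate (tert-butyl acrylate) | C=CC(=O)OC(C)(C)C | starting material
30 | tert-butyl 3-hydroxy-2-methylidenebutanoate (racemic) | CC(O)C(=C)C(=O)OC(C)(C)C | intermediate
31 | tert-butyl 3-acetoxy-2-methylidenebutanoate (racemic) | CC(OC(C)=O)C(=C)C(=O)OC(C)(C)C | intermediate (not isolated)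
32 | tert-butyl (2E)-2-(acetoxymethyl)but-2-enoate | C/C=C(/C(=O)OC(C)(C)C)COC(C)=O | intermediate
33 | (2E)-2-(acetoxymethyl)but-2-enoic acid | C/C=C(/C(=O)O)COC(C)=O | intermediate
34 | (2E)-2-(acetoxymethyl)but-2-enoic 2,4,6-trichlorobenzoic anhydride | C/C=C(/C(=O)OC(=O)c1c(Cl)cc(Cl)cc1Cl)COC(C)=O | intermediate (not isolated)
35 | (4Z,6R,7S,8S,9S,10R)-9-hydroxy-1-oxo-3,10-epoxygermacra-2,4,11(13)-trien-12,6-olid-8-yl (2E)-2-(acetoxymethyl)but-2-enoate (CNP0231561.1) | C=C1C(=O)O[C@@H]2/C=C(/C)C3=CC(=O)[C@](C)(O3)[C@@H](O)[C@@H](OC(=O)/C(=C/C)COC(C)=O)[C@@H]12 | target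

**Step count**
Total: 18 steps. Longest linear sequence: 12 steps (5 → 7 → 8 → 12 → 15 → 16 → 17 → 20 → 21 → 23 → 26 → 27 → 35; steps 3, 4, 6–14 and 18).

**Three steps most likely to fail**

Step 7 (key addition). The risks are addition outside the magnesium chelate (Felkin sense, giving the C10 epimer), enolisation of the methyl ketone, and slow attack of a hindered carbanion on a hindered ketone. The fallback sets out from the unprotected keto-diol 3. It is converted into its bis(chloromagnesium) alkoxide with t-BuMgCl (2 equiv, THF, −78 °C) and then treated with 13. The C9 oxygen is now covalently bound to magnesium and holds the ketone in a rigid five-membered chelate (the classical α-hydroxy ketone case), so attack anti to C8 should be enforced more strongly than by the acetal oxygen. This gives the N,O-acetal triol F1, which aqueous oxalic acid converts into the triol ynone F2. Kinetic ketalisation of F2 with 2-methoxypropene/PPTS at the vicinal secondary diol (the tertiary hydroxyl does not compete) comes back to the route at 15.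

Step 13 (ring closure). The risks are strain in closing the ring onto a preformed planar furanone, the wrong C6/C7 diastereomer, and oligomerisation. The fallback closes the ring before the furanone exists and sets out from 14, isolated after a neutral NH4Cl quench of step 7 instead of the acid hydrolysis. The reagents of steps 9–12 are applied in the same order:
- H5IO6 gives the aldehyde N,O-acetal F3.
- Vinylalane 19 gives the Baylis–Hillman-type adduct F4.
- NBS/Me2S gives the allylic bromide F5.
- DDQ gives the allylic alcohol F6, and MnO2 gives the enal F7.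

CrCl2 under high dilution then converts F7 through the allylchromium dichloride F8 and the ring-closed hydroxy ester F9 into the macrolactone N,O-acetal F10, whose ten-membered ring holds a linear alkyne instead of the furanone. Aqueous oxalic acid unmasks the macrocyclic hydroxy ynone lactone F11, and K2CO3/MeOH closes the furanone transannularly (5-endo-dig), coming back to the route at 26.

Step 18 (regioselective acylation). The risks are acylation at the C9 hydroxyl, diacylation, and base-promoted 8→9 acyl migration in the cis-diol. The fallback replaces base-catalysed acylation by tin-acetal activation and sets out from 27. Bu2SnO (toluene, reflux, water removed) gives the 8,9-O-dibutylstannylene acetal F12. The acid 33 is converted with 1-chloro-N,N,2-trimethylprop-1-en-1-amine into (2E)-2-(acetoxymethyl)but-2-enoyl chloride F13. Reaction of F12 with F13 at −20 °C without amine base acylates the tin-activated oxygen on the less hindered C8 and comes back to the route at 35.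

**Further compounds**
F1 | step 7 | (2R,6Z)-3-(1H-benzotriazol-1-yl)-3-ethoxy-8-[(4-methoxyphenyl)methoxy]-6-methyloct-6-en-4-yn-2-ol carrying at C2 the (1S,2R)-1,2-dihydroxy-2-[(4S)-2,2-dimethyl-1,3-dioxolan-4-yl]ethyl group (N,O-acetal triol, both C3 epimers) | CCOC(C#C/C(C)=C\COCc1ccc(OC)cc1)(n1nnc2ccccc21)[C@](C)(O)[C@@H](O)[C@@H](O)[C@@H]3COC(C)(C)O3
F2 | step 7 | triol ynone: 15 lacking the internal acetonide (free 8,9-diol, terminal acetonide kept) | COc1ccc(COC/C=C(/C)C#CC(=O)[C@](C)(O)[C@@H](O)[C@@H](O)[C@@H]2COC(C)(C)O2)cc1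
F3 | step 13 | aldehyde N,O-acetal: 14 with the terminal dioxolane cleaved to the C7 aldehyde | CCOC(C#C/C(C)=C\COCc1ccc(OC)cc1)(n1nnc2ccccc21)[C@](C)(O)[C@H]3OC(C)(C)O[C@H]3C=O
F4 | step 13 | Baylis–Hillman-type adduct of F3 with methyl propiolate-derived vinylalane (both carbinol epimers) | CCOC(C#C/C(C)=C\COCc1ccc(OC)cc1)(n1nnc2ccccc21)[C@](C)(O)[C@H]3OC(C)(C)O[C@H]3C(O)C(=C)C(=O)OC
F5 | step 13 | (Z)-2-(bromomethyl)enoate from F4 | CCOC(C#C/C(C)=C\COCc1ccc(OC)cc1)(n1nnc2ccccc21)[C@](C)(O)[C@H]3OC(C)(C)O[C@H]3/C=C(\CBr)C(=O)OC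
F6 | step 13 | allylic alcohol from F5 (PMB removed) | CCOC(C#C/C(C)=C\CO)(n1nnc2ccccc21)[C@](C)(O)[C@H]3OC(C)(C)O[C@H]3/C=C(\CBr)C(=O)OC
F7 | step 13 | Z-enal from F6 | CCOC(C#C/C(C)=C\C=O)(n1nnc2ccccc21)[C@](C)(O)[C@H]3OC(C)(C)O[C@H]3/C=C(\CBr)C(=O)OC
F8 | step 13 | allylchromium dichloride from F7 | CCOC(C#C/C(C)=C\C=O)(n1nnc2ccccc21)[C@](C)(O)[C@H]3OC(C)(C)O[C@H]3/C=C(\C[Cr](Cl)Cl)C(=O)OC
F9 | step 13 | ring-closed hydroxy ester with C1 as N,O-acetal and a C2–C3 alkyne in the ten-membered ring | C=C(C(=O)OC)[C@H]1[C@H](O)/C=C(/C)C#CC(OCC)(n2nnc3ccccc32)[C@](C)(O)[C@@H](OC(C)(C)O4)[C@@H]41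
F10 | step 13 | macrolactone N,O-acetal (12,6-olide of F9) | C=C1C(=O)O[C@@H]2/C=C(/C)C#CC(OCC)(n3nnc4ccccc43)[C@](C)(O)[C@@H](OC(C)(C)O5)[C@@H]5[C@@H]12
F11 | step 13 | macrocyclic hydroxy ynone lactone (10-hydroxy-1-oxo-germacr-4-en-2-yn-12,6-olide 8,9-acetonide) | C=C1C(=O)O[C@@H]2/C=C(/C)C#CC(=O)[C@](C)(O)[C@@H](OC(C)(C)O3)[C@@H]3[C@@H]12
F12 | step 18 | 8,9-O-dibutylstannylene acetal of 27 | C=C1C(=O)O[C@@H]2/C=C(/C)C3=CC(=O)[C@](C)(O3)[C@@H](O[Sn](CCCC)(CCCC)O4)[C@@H]4[C@@H]12
F13 | step 18 | (2E)-2-(acetoxymethyl)but-2-enoyl chloride | C/C=C(/C(=O)Cl)COC(C)=O
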